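**Retrosynthetic overview**
- The three esters go on one at a time: O4-propionylation last, the O3 acetate by opening the cyclic orthoacetate of the cis-3,4-diol (axial ester), the O5 ester by esterifying the C5 alcohol with (R)-2-methylbutanoic acid.
- The cis-3,4-diol comes from osmylation of a C3=C4 alkene anti to the C5 acyloxy group; the C5 stereocentre comes from Jacobsen epoxidation of the temporarily deconjugated 2,4-diene ester and E1cB re-opening.
- Key disconnection: C6–C1 and C3–C4 (made as C3=C4) in a one-pot [3+3] Michael/Wittig annulation of an ester-stabilised allylidenephosphorane with acrolein.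
- Enabling feature: C1 is the α-carbon of the methyl ester and C1=C2 is conjugated to it, so C1–C2–C3 is the γ/β/α triad of the phosphorane (nucleophilic at C1 and C3), while C6–C5–C4 is the β/α/carbonyl triad of acrolein (electrophilic at C6 and C4).
- Ring order: the cyclohexene, the only ring of the target, is closed in step 2; the epoxide (step 4) and the orthoester (step 8) are temporary rings.

Key step: step 2

Remark on the chemistry: the (S,S) manganese salen catalyst is assumed to attack the distal alkene of the deconjugated diene ester with the enantiofacial sense it shows for indene-type cyclic cis-alkenes; if the sense were opposite, the (R,R) catalyst would be used.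

**Step 1**
Reactants: 1 methyl (2E)-4-bromobut-2-enoate; 2 triphenylphosphine
Product: 3 [(2E)-4-methoxy-4-oxobut-2-en-1-yl]triphenylphosphonium bromide
Conditions: toluene, 25 °C
Reagents that add atoms: none
Why: SN2 quaternisation of the allylic bromide by the phosphine (Wittig salt formation) should leave the E alkene untouched.

**Step 2**
Reactants: 3 [(2E)-4-methoxy-4-oxobut-2-en-1-yl]triphenylphosphonium bromide; 4 acrolein
Product: 7 methyl cyclohexa-1,3-diene-1-carboxylate, via allylidenephosphorane 5 (not isolated), via oxopropyl ylide 6 (not isolated)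
Conditions: NaOH, H2O/CH2Cl2, 0 °C; then 4, CH2Cl2, 0 to 25 °C
Reagents that add atoms: none
Why: Ylide 5 is an ambident ester-stabilised allylidenephosphorane: its γ-carbon (the ester α-carbon, C1) adds in Michael fashion to the β-carbon of acrolein (C6), proton transfer from C1 to the enolate gives the conjugated ylide 6, and the ylide carbon (C3) then attacks the aldehyde carbon (C4) in an intramolecular Wittig olefination that expels Ph3PO. The closest known reaction type is exactly this [3+3] Michael/Wittig annulation of (3-alkoxycarbonylallylidene)phosphoranes with α,β-unsaturated aldehydes to cyclohexa-1,3-diene-1-carboxylates. The cyclohexadiene ring is closed in the Wittig event, a 6-exo-trig addition of C3 to the C4=O group followed by collapse of the oxaphosphetane to the C3=C4 bond. No stereocentre is formed; what the step fixes is constitution: the ester on C1, the C1=C2 alkene in its final place and a C3=C4 alkene that later carries both cis oxygens. The selectivity needed is 1,4-addition through the γ-carbon before 1,2-olefination, which the soft delocalised ylide and the unhindered β-carbon of acrolein favour; should olefination come first, the (Z)-trienoate closes the same C6–C1 bond by 6π-electrocyclisation and base-mediated conjugation leads to the same diene 7.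

**Step 3**
Reactants: 7 methyl cyclohexa-1,3-diene-1-carboxylate
Product: 9 methyl cyclohexa-2,4-diene-1-carboxylate (racemic), via lithium trienolate 8 (not isolated)
Conditions: LiN(iPr)2, DMPU, THF, −78 °C; then AcOH, −78 °C
Reagents that add atoms: none
Why: LiN(iPr)2 should remove a C5 hydrogen (the only sp3 C–H conjugated through the diene to the ester) to give trienolate 8, and kinetic α-protonation (deconjugative protonation of an extended ester enolate) gives the 2,4-diene, whose C1 stereocentre is racemic and becomes planar again in step 5.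

**Step 4**
Reactants: 9 methyl cyclohexa-2,4-diene-1-carboxylate (racemic)
Product: 10 methyl (1RS,4S,5R)-4,5-epoxycyclohex-2-ene-1-carboxylate
Conditions: (S,S)-N,N′-bis(3,5-di-tert-butylsalicylidene)cyclohexane-1,2-diaminomanganese chloride (5 mol %), N-methylmorpholine N-oxide, m-CPBA, CH2Cl2, −78 °C
Reagents that add atoms: 3-chloroperoxybenzoic acid OOC(=O)c1cccc(Cl)c1
Why: Jacobsen epoxidation should deliver oxygen to the cis-disubstituted, conjugated C4=C5 alkene, the electron-richer and less hindered end of the diene (C2=C3 is flanked by the ester-bearing C1), and the C2-symmetric salen ligand sets C4 (S) and C5 (R) whichever C1 epimer reacts.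

**Step 5**
Reactants: 10 methyl (1RS,4S,5R)-4,5-epoxycyclohex-2-ene-1-carboxylate
Product: 11 methyl (5R)-5-hydroxycyclohexa-1,3-diene-1-carboxylate
Conditions: DBU, CH2Cl2, 0 °C
Reagents that add atoms: none
Why: E1cB-type vinylogous elimination: DBU removes the acidic C1–H and the dienolate opens the allylic C4–O bond through C2=C3, restoring the conjugated dienoate while the C5–O bond and its configuration stay untouched, so both C1 epimers converge on the (5R)-alcohol.

**Step 6**
Reactants: 11 methyl (5R)-5-hydroxycyclohexa-1,3-diene-1-carboxylate; 12 (2R)-2-methylbutanoic acid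
Product: 13 methyl (5R)-5-{[(2R)-2-methylbutanoyl]oxy}cyclohexa-1,3-diene-1-carboxylate
Conditions: DCC, DMAP (cat.), CH2Cl2, −20 to 0 °C
Reagents that add atoms: none
Why: Steglich esterification acylates the alcohol oxygen without breaking the C5–O bond (retention) and without enolising the α-branched acid, so both stereocentres are carried over.

**Step 7**
Reactants: 13 methyl (5R)-5-{[(2R)-2-methylbutanoyl]oxy}cyclohexa-1,3-diene-1-carboxylate
Product: 14 methyl (3R,4R,5R)-3,4-dihydroxy-5-{[(2R)-2-methylbutanoyl]oxy}cyclohex-1-ene-1-carboxylate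
Conditions: OsO4 (2 mol %), N-methylmorpholine N-oxide, acetone/H2O, 0 °C
Reagents that add atoms: N-methylmorpholine N-oxide C[N+]1([O-])CCOCC1; water O
Why: Upjohn dihydroxylation: OsO4 should add suprafacially to the electron-richer γ,δ-alkene C3=C4 on the face opposite the allylic C5 acyloxy group, setting C3 (R) and C4 (R) cis to each other and trans to the C5 oxygen.

**Step 8**
Reactants: 14 methyl (3R,4R,5R)-3,4-dihydroxy-5-{[(2R)-2-methylbutanoyl]oxy}cyclohex-1-ene-1-carboxylate
Product: 16 methyl (3R,4S,5R)-3-acetoxy-4-hydroxy-5-{[(2R)-2-methylbutanoyl]oxy}cyclohex-1-ene-1-carboxylate, via cyclic orthoacetate 15 (not isolated)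
Conditions: MeC(OMe)3, camphorsulfonic acid (cat.), CH2Cl2, 25 °C; then AcOH/H2O, 25 °C
Reagents that add atoms: trimethyl orthoacetate CC(OC)(OC)OC; water O
Why: The cis-3,4-diol forms the cyclic orthoacetate 15, and mild acid hydrolysis through the dioxolan-2-ylium ion should collapse by the usual stereoelectronic preference to axial ester and equatorial alcohol, placing the acetate on the pseudo-axial allylic O3 and freeing O4.

**Step 9**
Reactants: 16 methyl (3R,4S,5R)-3-acetoxy-4-hydroxy-5-{[(2R)-2-methylbutanoyl]oxy}cyclohex-1-ene-1-carboxylate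
Product: 17 methyl (3R,4S,5R)-3-acetoxy-5-{[(2R)-2-methylbutanoyl]oxy}-4-(propanoyloxy)cyclohex-1-ene-1-carboxylate (target)
Conditions: (EtCO)2O, pyridine, DMAP (cat.), CH2Cl2, 0 to 25 °C
Reagents that add atoms: propanoic anhydride CCC(=O)OC(=O)CC
Why: DMAP-catalysed acylation of the only free hydroxyl (O4) with the anhydride touches no stereocentre.

**Compound list**
1 | methyl (2E)-4-bromobut-2-enoate | COC(=O)/C=C/CBr | starting material
2 | triphenylphosphine | c1ccc(cc1)P(c1ccccc1)c1ccccc1 | starting material
3 | [(2E)-4-methoxy-4-oxobut-2-en-1-yl]triphenylphosphonium bromide | COC(=O)/C=C/C[P+](c1ccccc1)(c1ccccc1)c1ccccc1.[Br-] | intermediate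
4 | acrolein (prop-2-enal) | C=CC=O | starting material
5 | methyl (2E)-4-(triphenyl-λ5-phosphanylidene)but-2-enoate (allylidenephosphorane) | COC(=O)/C=C/C=P(c1ccccc1)(c1ccccc1)c1ccccc1 | intermediate
6 | methyl (2E)-2-(3-oxopropyl)-4-(triphenyl-λ5-phosphanylidene)but-2-enoate | O=CCC/C(C(=O)OC)=C\C=P(c1ccccc1)(c1ccccc1)c1ccccc1 | intermediate
7 | methyl cyclohexa-1,3-diene-1-carboxylate | COC(=O)C1=CC=CCC1 | intermediate
8 | lithium (cyclohexa-2,4-dien-1-ylidene)(methoxy)methanolate (trienolate of 7) | COC([O-])=C1C=CC=CC1.[Li+] | intermediate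
9 | methyl cyclohexa-2,4-diene-1-carboxylate (racemic) | COC(=O)C1C=CC=CC1 | intermediate
10 | methyl (1RS,4S,5R)-4,5-epoxycyclohex-2-ene-1-carboxylate (both C1 epimers) | COC(=O)C1C=C[C@@H]2O[C@@H]2C1 | intermediate
11 | methyl (5R)-5-hydroxycyclohexa-1,3-diene-1-carboxylate | COC(=O)C1=CC=C[C@H](O)C1 | intermediate
12 | (2R)-2-methylbutanoic acid | CC[C@@H](C)C(=O)O | starting material
13 | methyl (5R)-5-{[(2R)-2-methylbutanoyl]oxy}cyclohexa-1,3-diene-1-carboxylate | COC(=O)C1=CC=C[C@H](OC(=O)[C@H](C)CC)C1 | intermediate
14 | methyl (3R,4R,5R)-3,4-dihydroxy-5-{[(2R)-2-methylbutanoyl]oxy}cyclohex-1-ene-1-carboxylate | O[C@@H]1[C@H](O)C=C(C(=O)OC)C[C@H]1OC(=O)[C@H](C)CC | intermediate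
15 | 3,4-O-(1-methoxyethylidene) cyclic orthoacetate of 14 (both epimers at the orthoester carbon) | COC1(C)O[C@@H]2[C@H](O1)C=C(C(=O)OC)C[C@H]2OC(=O)[C@H](C)CC | intermediate
16 | methyl (3R,4S,5R)-3-acetoxy-4-hydroxy-5-{[(2R)-2-methylbutanoyl]oxy}cyclohex-1-ene-1-carboxylate | O[C@@H]1[C@H](OC(C)=O)C=C(C(=O)OC)C[C@H]1OC(=O)[C@H](C)CC | intermediate
17 | methyl (3R,4S,5R)-3-acetoxy-5-{[(2R)-2-methylbutanoyl]oxy}-4-(propanoyloxy)cyclohex-1-ene-1-carboxylate | CCC(=O)O[C@@H]1[C@H](OC(C)=O)C=C(C(=O)OC)C[C@H]1OC(=O)[C@H](C)CC | target

**Step count and risks**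
Total steps: 9. Longest linear sequence: 9 steps (1 to 17).

Steps most likely to fail:

1. Step 4. What may go wrong: incomplete discrimination between the two alkenes of the diene or between their faces, and uncatalysed background epoxidation. Fallback: it sets out from 9 and comes back at 11. Buffered m-CPBA (NaHCO3, CH2Cl2, 0 °C) would epoxidise the distal alkene without asymmetric induction to give racemic methyl 4,5-epoxycyclohex-2-ene-1-carboxylate F1. DBU as in step 5 would give racemic methyl 5-hydroxycyclohexa-1,3-diene-1-carboxylate F2. A Sharpless kinetic resolution (Ti(OiPr)4, the diisopropyl tartrate enantiomer for which the (5S)-alcohol reacts fast, t-BuOOH, 4 Å sieves, CH2Cl2, −20 °C) would convert the (5S)-enantiomer into methyl (3R,4S,5S)-3,4-epoxy-5-hydroxycyclohex-1-ene-1-carboxylate F3, which is separated. The unreacted (5R)-alcohol is 11.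

2. Step 6. What may go wrong: base-induced 1,4-elimination (aromatisation) of the dienol or its ester during activation, and slow coupling of the α-branched acid. Fallback: it sets out from 11 and comes back at 14. Upjohn dihydroxylation of the free dienol (OsO4, N-methylmorpholine N-oxide, anti to the allylic hydroxyl) would give methyl (3R,4S,5R)-3,4,5-trihydroxycyclohex-1-ene-1-carboxylate F4. 2,2-Dimethoxypropane with camphorsulfonic acid would protect the cis-diol as methyl 3,4-O-isopropylideneshikimate F5. Steglich esterification of the remaining C5 hydroxyl with 12 would give the 5-O-[(2R)-2-methylbutanoyl] acetonide F6. Aqueous acetic acid would remove the acetonide to give 14.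

3. Step 8. What may go wrong: unselective collapse of the orthoester (acetate delivered to O4) or acyl migration among O3, O4 and O5 under the acidic conditions. Fallback: it sets out from 14 and comes back at 17, reversing the order of the two acylations. Bu2SnO (toluene, reflux) would give the 3,4-O-dibutylstannylene acetal F7, which propanoyl chloride (0 °C) should acylate at the equatorial O4 to give methyl (3R,4R,5R)-3-hydroxy-5-{[(2R)-2-methylbutanoyl]oxy}-4-(propanoyloxy)cyclohex-1-ene-1-carboxylate F8. Acetylation of the remaining O3 (Ac2O, pyridine, DMAP) would give 17.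

**Further compounds**
F1 | step 4 | methyl 4,5-epoxycyclohex-2-ene-1-carboxylate (racemic) | COC(=O)C1C=CC2OC2C1
F2 | step 4 | methyl 5-hydroxycyclohexa-1,3-diene-1-carboxylate (racemic) | COC(=O)C1=CC=CC(O)C1
F3 | step 4 | methyl (3R,4S,5S)-3,4-epoxy-5-hydroxycyclohex-1-ene-1-carboxylate | COC(=O)C1=C[C@H]2O[C@H]2[C@@H](O)C1
F4 | step 6 | methyl (3R,4S,5R)-3,4,5-trihydroxycyclohex-1-ene-1-carboxylate (methyl shikimate) | O[C@@H]1[C@H](O)C=C(C(=O)OC)C[C@H]1O
F5 | step 6 | methyl 3,4-O-isopropylideneshikimate | CC1(C)O[C@@H]2[C@H](O1)C=C(C(=O)OC)C[C@H]2O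
F6 | step 6 | methyl 3,4-O-isopropylidene-5-O-[(2R)-2-methylbutanoyl]shikimate | CC1(C)O[C@@H]2[C@H](O1)C=C(C(=O)OC)C[C@H]2OC(=O)[C@H](C)CC
F7 | step 8 | 3,4-O-dibutylstannylene acetal of 14 | CCCC[Sn]1(CCCC)O[C@@H]2[C@H](O1)C=C(C(=O)OC)C[C@H]2OC(=O)[C@H](C)CC
F8 | step 8 | methyl (3R,4R,5R)-3-hydroxy-5-{[(2R)-2-methylbutanoyl]oxy}-4-(propanoyloxy)cyclohex-1-ene-1-carboxylate | CCC(=O)O[C@@H]1[C@H](O)C=C(C(=O)OC)C[C@H]1OC(=O)[C@H](C)CC
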